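## Retrosynthetic overview

- The ten-membered carbocycle is closed last, at the Z-C2=C3 bond, by ring-closing metathesis of a butenolide that carries two vinyl oxiranes; only protecting-group and acyl exchanges follow.
- The butenolide comes from a Ni/Cr coupling of a tetrasubstituted (Z)-enol triflate (C7–C10, C1, C14, C11–C13) with a C3–C6 epoxy aldehyde, which lactonises in situ and sets C6.
- Triflate half: Evans glycolate alkylation (C8) with a dienyl iodide, Shi epoxidation (C1, C10), Claisen condensation with a C11–C13 ester, enol triflation.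
- Aldehyde half: (Z)-3-iodobutenol, Stille vinylation, Sharpless epoxidation (C4, C5), oxidation.
- Ring order: the two oxiranes (on separate halves), then the butenolide, then the ten-membered ring.

Assumption: names use germacrane numbering (ring C1–C10; C6–O–C12(=O)–C11=C7; C13 on C11; C14 on C10; C15 on C4), so the target is (1R,4R,5S,6S,8S,10S) with a 2Z alkene; DMB = 3,4-dimethoxybenzyl, PMB = 4-methoxybenzyl.

## Route

Step 1
Reactants: 1 4-methoxybenzyl alcohol; 2 ethyl 2-(diethoxyphosphoryl)acrylate; 3 acrolein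
Product: 5 ethyl (2E)-2-{[(4-methoxybenzyl)oxy]methyl}penta-2,4-dienoate, via phosphonate carbanion 4 (not isolated)
Conditions: NaH (1.0 equiv), THF, 0 °C; 2, 0 °C; then 3, −78 → 0 °C
Reagents that add atoms: sodium hydride, [Na+].[H-] (its Na+ stays in 4 only)
Why: Tandem oxa-Michael addition/Horner–Wadsworth–Emmons olefination, in which the alkoxide of 1 adds to the vinylphosphonate and the resulting carbanion olefinates acrolein with the usual E preference of α-branched phosphonoacetates (ester trans to vinyl; minor Z isomer removed by chromatography), no stereocentre being formed.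

Step 2
Reactants: 5 ethyl (2E)-2-{[(4-methoxybenzyl)oxy]methyl}penta-2,4-dienoate
Product: 6 (2Z)-2-{[(4-methoxybenzyl)oxy]methyl}penta-2,4-dien-1-ol
Conditions: DIBAL-H (2.2 equiv), CH2Cl2, −78 °C; Rochelle salt
Reagents that add atoms: none
Why: DIBAL-H reduction of the conjugated ester by 1,2-hydride delivery gives the allylic alcohol without touching the diene or the PMB ether.

Step 3
Reactants: 6 (2Z)-2-{[(4-methoxybenzyl)oxy]methyl}penta-2,4-dien-1-ol
Product: 7 1-({[(2E)-2-(iodomethyl)penta-2,4-dien-1-yl]oxy}methyl)-4-methoxybenzene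
Conditions: PPh3, I2, imidazole, CH2Cl2, 0 °C, dark
Reagents that add atoms: iodine, II
Why: Appel-type iodination turns the primary allylic alcohol into an SN2-reactive allylic iodide under neutral conditions that keep the alkene geometry.

Step 4
Reactants: 8 (3,4-dimethoxyphenyl)methanol; 9 bromoacetic acid
Product: 10 2-[(3,4-dimethoxybenzyl)oxy]acetic acid
Conditions: NaH (2.5 equiv), THF, 0 °C → reflux; then 1 M HCl
Reagents that add atoms: none
Why: Williamson ether synthesis, the sodium alkoxide of 8 displacing bromide from sodium bromoacetate.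

Step 5
Reactants: 10 2-[(3,4-dimethoxybenzyl)oxy]acetic acid; 11 (4R)-4-benzyl-1,3-oxazolidin-2-one
Product: 13 (4R)-4-benzyl-3-{[(3,4-dimethoxybenzyl)oxy]acetyl}-1,3-oxazolidin-2-one, via mixed pivalic anhydride 12 (not isolated)
Conditions: PivCl, Et3N, THF, −78 → 0 °C; then 11/n-BuLi (THF, −78 °C), −78 → 0 °C
Reagents that add atoms: pivaloyl chloride, CC(C)(C)C(=O)Cl (its atoms stay in 12 only)
Why: N-acylation of the lithiated Evans oxazolidinone by the mixed anhydride, which is attacked at the less hindered glycolyl carbonyl; the auxiliary stereocentre is that of 11.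

Step 6
Reactants: 13 (4R)-4-benzyl-3-{[(3,4-dimethoxybenzyl)oxy]acetyl}-1,3-oxazolidin-2-one; 7 1-({[(2E)-2-(iodomethyl)penta-2,4-dien-1-yl]oxy}methyl)-4-methoxybenzene
Product: 14 (4R)-4-benzyl-3-[(2S,4Z)-2-[(3,4-dimethoxybenzyl)oxy]-4-{[(4-methoxybenzyl)oxy]methyl}hepta-4,6-dienoyl]-1,3-oxazolidin-2-one
Conditions: NaHMDS, THF, −78 °C; then 7, −78 → −45 °C
Reagents that add atoms: none
Why: Evans glycolate alkylation, the chelated sodium Z-enolate being alkylated by the allylic iodide on the face opposite the benzyl group of the (R)-auxiliary, which sets C8 as S.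

Step 7
Reactants: 14 (4R)-4-benzyl-3-[(2S,4Z)-2-[(3,4-dimethoxybenzyl)oxy]-4-{[(4-methoxybenzyl)oxy]methyl}hepta-4,6-dienoyl]-1,3-oxazolidin-2-one
Product: 15 (2S,4Z)-2-[(3,4-dimethoxybenzyl)oxy]-N-methoxy-4-{[(4-methoxybenzyl)oxy]methyl}-N-methylhepta-4,6-dienamide
Conditions: MeONHMe·HCl, AlMe3, CH2Cl2, −20 → 0 °C
Reagents that add atoms: N,O-dimethylhydroxylamine hydrochloride, CNOC.Cl
Why: Weinreb transamidation, the aluminium amide attacking the exocyclic imide carbonyl (activated by the α-alkoxy group) and releasing the auxiliary without epimerising C8.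

Step 8
Reactants: 15 (2S,4Z)-2-[(3,4-dimethoxybenzyl)oxy]-N-methoxy-4-{[(4-methoxybenzyl)oxy]methyl}-N-methylhepta-4,6-dienamide
Product: 16 (2S)-2-[(3,4-dimethoxybenzyl)oxy]-N-methoxy-3-[(2S,3R)-2-{[(4-methoxybenzyl)oxy]methyl}-3-vinyloxiran-2-yl]-N-methylpropanamide
Conditions: D-fructose-derived Shi ketone (0.3 equiv), Oxone, K2CO3, Bu4NHSO4, MeCN–DMM–aq. Na2B4O7/EDTA, −5 °C
Reagents that add atoms: potassium peroxymonosulfate (Oxone), OOS(=O)(=O)[O-].[K+]
Why: Shi asymmetric epoxidation, the chiral dioxirane attacking the more electron-rich trisubstituted alkene of the diene through a spiro transition state on the face that gives R at the CH carbon (the sense seen with E-β-methylstyrene), the stereospecific syn addition then fixing C1 as R and C10 as S.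

Step 9
Reactants: 8 (3,4-dimethoxyphenyl)methanol; 17 methyl acrylate
Product: 18 methyl 3-[(3,4-dimethoxybenzyl)oxy]propanoate
Conditions: NaH (5 mol%), THF, 0 → 23 °C
Reagents that add atoms: none
Why: Base-catalysed oxa-Michael addition of the benzylic alkoxide to the acrylate.

Step 10
Reactants: 16 (2S)-2-[(3,4-dimethoxybenzyl)oxy]-N-methoxy-3-[(2S,3R)-2-{[(4-methoxybenzyl)oxy]methyl}-3-vinyloxiran-2-yl]-N-methylpropanamide; 18 methyl 3-[(3,4-dimethoxybenzyl)oxy]propanoate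
Product: 19 methyl (4S)-4-[(3,4-dimethoxybenzyl)oxy]-2-{[(3,4-dimethoxybenzyl)oxy]methyl}-5-[(2S,3R)-2-{[(4-methoxybenzyl)oxy]methyl}-3-vinyloxiran-2-yl]-3-oxopentanoate (C2 epimers)
Conditions: LDA, 18, THF, −78 °C; then 16, −78 °C; aq. NH4Cl
Reagents that add atoms: none
Why: Crossed Claisen condensation, the lithium enolate of 18 (kept at −78 °C to avoid β-elimination) adding to the Weinreb amide to give a chelated tetrahedral intermediate that collapses only on work-up, so C8 is not epimerised and the C11 mixture disappears in step 11.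

Step 11
Reactants: 19 methyl (4S)-4-[(3,4-dimethoxybenzyl)oxy]-2-{[(3,4-dimethoxybenzyl)oxy]methyl}-5-[(2S,3R)-2-{[(4-methoxybenzyl)oxy]methyl}-3-vinyloxiran-2-yl]-3-oxopentanoate
Product: 20 methyl (2Z,4S)-4-[(3,4-dimethoxybenzyl)oxy]-2-{[(3,4-dimethoxybenzyl)oxy]methyl}-5-[(2S,3R)-2-{[(4-methoxybenzyl)oxy]methyl}-3-vinyloxiran-2-yl]-3-{[(trifluoromethyl)sulfonyl]oxy}pent-2-enoate
Conditions: NaH, THF, 0 °C; then PhNTf2, 0 → 23 °C
Reagents that add atoms: N-phenylbis(trifluoromethanesulfonimide), O=S(=O)(N(c1ccccc1)S(=O)(=O)C(F)(F)F)C(F)(F)F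
Why: O-triflation of the chelated U-shaped sodium enolate of the β-keto ester gives the (Z)-enol triflate with OTf cis to the ester, the geometry needed for lactonisation.

Step 12
Reactants: 21 but-2-yn-1-ol
Product: 23 (2Z)-3-iodobut-2-en-1-ol, via cyclic alkenylaluminate 22 (not isolated)
Conditions: Red-Al, THF, 0 → 23 °C; then I2, −78 → 0 °C
Reagents that add atoms: sodium bis(2-methoxyethoxy)aluminium hydride, [Na+].[AlH2-](OCCOC)OCCOC (its atoms stay in 22 only); iodine, II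
Why: Hydroxyl-directed trans-hydroalumination of the propargylic alcohol followed by iodinolysis with retention gives the (Z)-3-iodoallylic alcohol.

Step 13
Reactants: 23 (2Z)-3-iodobut-2-en-1-ol; 24 tributyl(vinyl)stannane
Product: 25 (2Z)-3-methylpenta-2,4-dien-1-ol
Conditions: PdCl2(MeCN)2 (5 mol%), DMF, 23 °C; KF work-up
Reagents that add atoms: none
Why: Stille cross-coupling of the vinyl iodide proceeds with retention of the alkene geometry, so the vinyl group stays cis to CH2OH.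

Step 14
Reactants: 25 (2Z)-3-methylpenta-2,4-dien-1-ol
Product: 26 [(2S,3R)-3-methyl-3-vinyloxiran-2-yl]methanol
Conditions: Ti(OiPr)4, L-(+)-diethyl tartrate, t-BuOOH, 4 Å MS, CH2Cl2, −20 °C
Reagents that add atoms: tert-butyl hydroperoxide, CC(C)(C)OO
Why: Sharpless asymmetric epoxidation of the 3,3-disubstituted allylic alcohol, in which only the alkene bound to titanium through the CH2OH reacts and L-(+)-tartrate delivers oxygen to the face that gives the (2S,3R)-oxirane, i.e. C5 S and C4 R.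

Step 15
Reactants: 26 [(2S,3R)-3-methyl-3-vinyloxiran-2-yl]methanol
Product: 27 (2R,3R)-3-methyl-3-vinyloxirane-2-carbaldehyde
Conditions: Dess–Martin periodinane, NaHCO3, CH2Cl2, 0 °C; used at once
Reagents that add atoms: none
Why: Buffered Dess–Martin oxidation gives the epoxy aldehyde without opening the vinyl oxirane or epimerising C5 (the descriptor changes only because CHO outranks C4).

Step 16
Reactants: 20 methyl (2Z,4S)-4-[(3,4-dimethoxybenzyl)oxy]-2-{[(3,4-dimethoxybenzyl)oxy]methyl}-5-[(2S,3R)-2-{[(4-methoxybenzyl)oxy]methyl}-3-vinyloxiran-2-yl]-3-{[(trifluoromethyl)sulfonyl]oxy}pent-2-enoate; 27 (2R,3R)-3-methyl-3-vinyloxirane-2-carbaldehyde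
Product: 29 (5S)-4-{(1S)-1-[(3,4-dimethoxybenzyl)oxy]-2-[(2S,3R)-2-{[(4-methoxybenzyl)oxy]methyl}-3-vinyloxiran-2-yl]ethyl}-3-{[(3,4-dimethoxybenzyl)oxy]methyl}-5-[(2S,3R)-3-methyl-3-vinyloxiran-2-yl]furan-2(5H)-one, via open hydroxy ester 28 (not isolated)
Conditions: CrCl2 (5 equiv), NiCl2 (2 mol%), DMF–THF, 23 °C
Reagents that add atoms: none
Why: Nozaki–Hiyama–Kishi coupling, in which nickel inserts into the vinyl triflate with retention, the alkenylchromium adds to the aldehyde under Felkin–Anh control (anti to the oxirane C–O bond) to set C6 as S, and the chromium alkoxide lactonises onto the cis ester to close the butenolide.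

Step 17
Reactants: 29 (5S)-4-{(1S)-1-[(3,4-dimethoxybenzyl)oxy]-2-[(2S,3R)-2-{[(4-methoxybenzyl)oxy]methyl}-3-vinyloxiran-2-yl]ethyl}-3-{[(3,4-dimethoxybenzyl)oxy]methyl}-5-[(2S,3R)-3-methyl-3-vinyloxiran-2-yl]furan-2(5H)-one
Product: 30 (1R,4R,5S,6S,8S,10S)-8,13-bis[(3,4-dimethoxybenzyl)oxy]-1,10:4,5-diepoxy-14-[(4-methoxybenzyl)oxy]germacra-2Z,7(11)-dien-12,6-olide
Conditions: Grubbs II (15 mol%), toluene (0.5 mM), 80 °C
Reagents that add atoms: none
Why: Ring-closing metathesis of the two terminal vinyl groups closes the ten-membered carbocycle, the ring favouring the Z alkene (cis-cyclodecene is more stable than trans) and no stereocentre being touched.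

Step 18
Reactants: 30 (1R,4R,5S,6S,8S,10S)-8,13-bis[(3,4-dimethoxybenzyl)oxy]-1,10:4,5-diepoxy-14-[(4-methoxybenzyl)oxy]germacra-2Z,7(11)-dien-12,6-olide
Product: 31 (1R,4R,5S,6S,8S,10S)-1,10:4,5-diepoxy-8,13-dihydroxy-14-[(4-methoxybenzyl)oxy]germacra-2Z,7(11)-dien-12,6-olide
Conditions: DDQ (2.4 equiv), CH2Cl2–pH 7 buffer (10:1), 0 °C
Reagents that add atoms: none
Why: Oxidative benzyl ether cleavage, DDQ oxidising the electron-richer 3,4-dimethoxybenzyl ethers much faster than the 4-methoxybenzyl ether, so both DMB groups are removed while the PMB ether at C14 stays.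

Step 19
Reactants: 31 (1R,4R,5S,6S,8S,10S)-1,10:4,5-diepoxy-8,13-dihydroxy-14-[(4-methoxybenzyl)oxy]germacra-2Z,7(11)-dien-12,6-olide
Product: 32 (1R,4R,5S,6S,8S,10S)-13-acetoxy-1,10:4,5-diepoxy-8-hydroxy-14-[(4-methoxybenzyl)oxy]germacra-2Z,7(11)-dien-12,6-olide
Conditions: AcCl (1.1 equiv), 2,4,6-collidine, CH2Cl2, −78 °C
Reagents that add atoms: acetyl chloride, CC(=O)Cl
Why: Chemoselective acylation of the unhindered primary allylic alcohol over the hindered secondary one, using a weak hindered base that does not deprotonate the butenolide γ-position.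

Step 20
Reactants: 32 (1R,4R,5S,6S,8S,10S)-13-acetoxy-1,10:4,5-diepoxy-8-hydroxy-14-[(4-methoxybenzyl)oxy]germacra-2Z,7(11)-dien-12,6-olide
Product: 33 (1R,4R,5S,6S,8S,10S)-13-acetoxy-1,10:4,5-diepoxy-8-(methacryloyloxy)-14-[(4-methoxybenzyl)oxy]germacra-2Z,7(11)-dien-12,6-olide
Conditions: methacrylic anhydride, DMAP (cat.), pyridine, CH2Cl2, 0 → 23 °C
Reagents that add atoms: methacrylic anhydride, C=C(C)C(=O)OC(=O)C(C)=C
Why: DMAP-catalysed acylation of the remaining secondary alcohol with the anhydride under mildly basic conditions.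

Step 21
Reactants: 33 (1R,4R,5S,6S,8S,10S)-13-acetoxy-1,10:4,5-diepoxy-8-(methacryloyloxy)-14-[(4-methoxybenzyl)oxy]germacra-2Z,7(11)-dien-12,6-olide
Product: 34 (1R,4R,5S,6S,8S,10S)-13-acetoxy-1,10:4,5-diepoxy-14-hydroxy-8-(methacryloyloxy)germacra-2Z,7(11)-dien-12,6-olide (CNP0207684.1)
Conditions: DDQ (1.5 equiv), CH2Cl2–pH 7 buffer (10:1), 0 → 23 °C
Reagents that add atoms: none
Why: DDQ oxidative removal of the PMB ether under buffered neutral conditions frees the C14 alcohol without affecting the esters, the oxiranes or the alkene.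

## Compound list

1 | 4-methoxybenzyl alcohol | COc1ccc(CO)cc1 | starting material
2 | ethyl 2-(diethoxyphosphoryl)acrylate | CCOC(=O)C(=C)P(=O)(OCC)OCC | starting material
3 | acrolein | C=CC=O | starting material
4 | sodium carbanion of ethyl 2-(diethoxyphosphoryl)-3-[(4-methoxybenzyl)oxy]propanoate | CCOC(=O)[C-](COCc1ccc(OC)cc1)P(=O)(OCC)OCC.[Na+] | intermediate
5 | ethyl (2E)-2-{[(4-methoxybenzyl)oxy]methyl}penta-2,4-dienoate | CCOC(=O)/C(COCc1ccc(OC)cc1)=C/C=C | intermediate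
6 | (2Z)-2-{[(4-methoxybenzyl)oxy]methyl}penta-2,4-dien-1-ol | OC/C(COCc1ccc(OC)cc1)=C/C=C | intermediate
7 | 1-({[(2E)-2-(iodomethyl)penta-2,4-dien-1-yl]oxy}methyl)-4-methoxybenzene | IC/C(COCc1ccc(OC)cc1)=C/C=C | intermediate
8 | (3,4-dimethoxyphenyl)methanol | COc1ccc(CO)cc1OC | starting material
9 | bromoacetic acid | OC(=O)CBr | starting material
10 | 2-[(3,4-dimethoxybenzyl)oxy]acetic acid | COc1ccc(COCC(=O)O)cc1OC | intermediate
11 | (4R)-4-benzyl-1,3-oxazolidin-2-one | O=C1N[C@H](Cc2ccccc2)CO1 | starting material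
12 | 2-[(3,4-dimethoxybenzyl)oxy]acetic pivalic anhydride | COc1ccc(COCC(=O)OC(=O)C(C)(C)C)cc1OC | intermediate
13 | (4R)-4-benzyl-3-{[(3,4-dimethoxybenzyl)oxy]acetyl}-1,3-oxazolidin-2-one | COc1ccc(COCC(=O)N2[C@H](Cc3ccccc3)COC2=O)cc1OC | intermediate
14 | (4R)-4-benzyl-3-[(2S,4Z)-2-[(3,4-dimethoxybenzyl)oxy]-4-{[(4-methoxybenzyl)oxy]methyl}hepta-4,6-dienoyl]-1,3-oxazolidin-2-one | O=C1OC[C@@H](Cc2ccccc2)N1C(=O)[C@@H](OCc1ccc(OC)c(OC)c1)C/C(COCc1ccc(OC)cc1)=C/C=C | intermediate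
15 | (2S,4Z)-2-[(3,4-dimethoxybenzyl)oxy]-N-methoxy-4-{[(4-methoxybenzyl)oxy]methyl}-N-methylhepta-4,6-dienamide | CON(C)C(=O)[C@@H](OCc1ccc(OC)c(OC)c1)C/C(COCc1ccc(OC)cc1)=C/C=C | intermediate
16 | (2S)-2-[(3,4-dimethoxybenzyl)oxy]-N-methoxy-3-[(2S,3R)-2-{[(4-methoxybenzyl)oxy]methyl}-3-vinyloxiran-2-yl]-N-methylpropanamide | CON(C)C(=O)[C@@H](OCc1ccc(OC)c(OC)c1)C[C@@]1(COCc2ccc(OC)cc2)O[C@@H]1C=C | intermediate
17 | methyl acrylate | C=CC(=O)OC | starting material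
18 | methyl 3-[(3,4-dimethoxybenzyl)oxy]propanoate | COC(=O)CCOCc1ccc(OC)c(OC)c1 | intermediate
19 | methyl (4S)-4-[(3,4-dimethoxybenzyl)oxy]-2-{[(3,4-dimethoxybenzyl)oxy]methyl}-5-[(2S,3R)-2-{[(4-methoxybenzyl)oxy]methyl}-3-vinyloxiran-2-yl]-3-oxopentanoate (C2 epimers) | COC(=O)C(COCc1ccc(OC)c(OC)c1)C(=O)[C@@H](OCc1ccc(OC)c(OC)c1)C[C@@]1(COCc2ccc(OC)cc2)O[C@@H]1C=C | intermediate
20 | methyl (2Z,4S)-4-[(3,4-dimethoxybenzyl)oxy]-2-{[(3,4-dimethoxybenzyl)oxy]methyl}-5-[(2S,3R)-2-{[(4-methoxybenzyl)oxy]methyl}-3-vinyloxiran-2-yl]-3-{[(trifluoromethyl)sulfonyl]oxy}pent-2-enoate | COC(=O)/C(COCc1ccc(OC)c(OC)c1)=C(\OS(=O)(=O)C(F)(F)F)[C@@H](OCc1ccc(OC)c(OC)c1)C[C@@]1(COCc2ccc(OC)cc2)O[C@@H]1C=C | intermediate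
21 | but-2-yn-1-ol | CC#CCO | starting material
22 | sodium 2,2-bis(2-methoxyethoxy)-3-methyl-2,5-dihydro-1,2-oxaluminol-2-uide (cyclic alkenylaluminate) | CC1=CCO[Al-]1(OCCOC)OCCOC.[Na+] | intermediate
23 | (2Z)-3-iodobut-2-en-1-ol | C/C(I)=C/CO | intermediate
24 | tributyl(vinyl)stannane | C=C[Sn](CCCC)(CCCC)CCCC | starting material
25 | (2Z)-3-methylpenta-2,4-dien-1-ol | C=C/C(C)=C\CO | intermediate
26 | [(2S,3R)-3-methyl-3-vinyloxiran-2-yl]methanol | C=C[C@@]1(C)O[C@H]1CO | intermediate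
27 | (2R,3R)-3-methyl-3-vinyloxirane-2-carbaldehyde | C=C[C@@]1(C)O[C@H]1C=O | intermediate
28 | open hydroxy ester from 20 and 27: methyl pent-2-enoate as 20 with the OTf replaced by an (S)-hydroxy[(2S,3R)-3-methyl-3-vinyloxiran-2-yl]methyl group cis to CO2Me (formed as its chromium(III) alkoxide) | C=C[C@@]1(C)O[C@H]1[C@@H](O)/C(=C(\C(=O)OC)COCc1ccc(OC)c(OC)c1)[C@@H](OCc1ccc(OC)c(OC)c1)C[C@@]1(COCc2ccc(OC)cc2)O[C@@H]1C=C | intermediate
29 | (5S)-4-{(1S)-1-[(3,4-dimethoxybenzyl)oxy]-2-[(2S,3R)-2-{[(4-methoxybenzyl)oxy]methyl}-3-vinyloxiran-2-yl]ethyl}-3-{[(3,4-dimethoxybenzyl)oxy]methyl}-5-[(2S,3R)-3-methyl-3-vinyloxiran-2-yl]furan-2(5H)-one | C=C[C@@]1(C)O[C@H]1[C@H]1OC(=O)C(COCc2ccc(OC)c(OC)c2)=C1[C@@H](OCc1ccc(OC)c(OC)c1)C[C@@]1(COCc2ccc(OC)cc2)O[C@@H]1C=C | intermediate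
30 | (1R,4R,5S,6S,8S,10S)-8,13-bis[(3,4-dimethoxybenzyl)oxy]-1,10:4,5-diepoxy-14-[(4-methoxybenzyl)oxy]germacra-2Z,7(11)-dien-12,6-olide | COc1ccc(CO[C@H]2C[C@@]3(COCc4ccc(OC)cc4)O[C@@H]3/C=C\[C@@]3(C)O[C@H]3[C@H]3OC(=O)C(COCc4ccc(OC)c(OC)c4)=C23)cc1OC | intermediate
31 | (1R,4R,5S,6S,8S,10S)-1,10:4,5-diepoxy-8,13-dihydroxy-14-[(4-methoxybenzyl)oxy]germacra-2Z,7(11)-dien-12,6-olide | O[C@H]1C[C@@]2(COCc3ccc(OC)cc3)O[C@@H]2/C=C\[C@@]2(C)O[C@H]2[C@H]2OC(=O)C(CO)=C12 | intermediate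
32 | (1R,4R,5S,6S,8S,10S)-13-acetoxy-1,10:4,5-diepoxy-8-hydroxy-14-[(4-methoxybenzyl)oxy]germacra-2Z,7(11)-dien-12,6-olide | O[C@H]1C[C@@]2(COCc3ccc(OC)cc3)O[C@@H]2/C=C\[C@@]2(C)O[C@H]2[C@H]2OC(=O)C(COC(C)=O)=C12 | intermediate
33 | (1R,4R,5S,6S,8S,10S)-13-acetoxy-1,10:4,5-diepoxy-8-(methacryloyloxy)-14-[(4-methoxybenzyl)oxy]germacra-2Z,7(11)-dien-12,6-olide | C=C(C)C(=O)O[C@H]1C[C@@]2(COCc3ccc(OC)cc3)O[C@@H]2/C=C\[C@@]2(C)O[C@H]2[C@H]2OC(=O)C(COC(C)=O)=C12 | intermediate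
34 | (1R,4R,5S,6S,8S,10S)-13-acetoxy-1,10:4,5-diepoxy-14-hydroxy-8-(methacryloyloxy)germacra-2Z,7(11)-dien-12,6-olide (CNP0207684.1) | C=C(C)C(=O)O[C@H]1C[C@@]2(CO)O[C@@H]2/C=C\[C@@]2(C)O[C@H]2[C@H]2OC(=O)C(COC(C)=O)=C12 | target

## Step count and risks

Total step count: 21.

Longest linear sequence: 14 steps (1, 2, 3, 6, 7, 8, 10, 11, 16, 17, 18, 19, 20, 21). The other branches are steps 4–5 (glycolate imide), step 9 (C11–C13 ester) and steps 12–15 (epoxy aldehyde).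

Steps most likely to fail:

Step 8 (Shi epoxidation). The diene carries an allylic ether that deactivates the target alkene, and regio- and enantioselectivity rest on analogy. The fallback sets the oxirane before the C8–C9 bond by a hydroxyl-directed epoxidation. It sets out from 6 (with 13) and comes back at 16. Sharpless epoxidation of 6 (Ti(OiPr)4, D-(−)-diethyl tartrate, t-BuOOH, −20 °C; the C9 hydroxyl directs) gives [(2S,3R)-2-{[(4-methoxybenzyl)oxy]methyl}-3-vinyloxiran-2-yl]methanol F1. Tf2O and 2,6-lutidine at −78 °C give [(2R,3R)-2-{[(4-methoxybenzyl)oxy]methyl}-3-vinyloxiran-2-yl]methyl trifluoromethanesulfonate F2, used at once. F2 alkylates the sodium enolate of 13 (NaHMDS, THF, −78 °C) to (4R)-4-benzyl-3-{(2S)-2-[(3,4-dimethoxybenzyl)oxy]-3-[(2S,3R)-2-{[(4-methoxybenzyl)oxy]methyl}-3-vinyloxiran-2-yl]propanoyl}-1,3-oxazolidin-2-one F3. Transamidation with MeONHMe·HCl and i-PrMgCl (THF, −20 °C, no Lewis-acidic aluminium near the oxirane) returns to 16.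

Step 16 (Ni/Cr coupling). The triflate is tetrasubstituted and hindered, and nickel(0) may also attack the vinyl oxiranes. The fallback makes a discrete alkenylmagnesium reagent instead. It sets out from 20 (with 27) and comes back at 29. Addition–elimination of sodium 4-methylbenzenethiolate to 20 (THF, 0 °C) gives methyl (2Z,4S)-4-[(3,4-dimethoxybenzyl)oxy]-2-{[(3,4-dimethoxybenzyl)oxy]methyl}-5-[(2S,3R)-2-{[(4-methoxybenzyl)oxy]methyl}-3-vinyloxiran-2-yl]-3-[(4-methylphenyl)sulfanyl]pent-2-enoate F4. mCPBA (1.0 equiv, −78 °C) gives the corresponding 3-[(4-methylphenyl)sulfinyl]pent-2-enoate F5. Sulfoxide–magnesium exchange (i-PrMgCl, THF, −78 °C) gives the ester-chelated alkenylmagnesium chloride, which adds to 27 and lactonises to 29.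

Step 17 (ring-closing metathesis). A ten-membered ring must close between two oxiranes, and the vinyl group on the quaternary C4 may not load the catalyst, so oligomers can win. The fallback is a relay metathesis that places ruthenium on C3. It sets out from 23 (with 20) and comes back at 30. Stille coupling of 23 with (E)-tributyl[3-(allyloxy)prop-1-en-1-yl]stannane gives (2Z,4E)-6-(allyloxy)-3-methylhexa-2,4-dien-1-ol F6. Sharpless epoxidation (L-(+)-diethyl tartrate) gives {(2S,3R)-3-[(1E)-3-(allyloxy)prop-1-en-1-yl]-3-methyloxiran-2-yl}methanol F7. Dess–Martin oxidation gives (2R,3R)-3-[(1E)-3-(allyloxy)prop-1-en-1-yl]-3-methyloxirane-2-carbaldehyde F8. Ni/Cr coupling of F8 with 20 as in step 16 gives the relay butenolide, 29 with the C4 vinyl replaced by (1E)-3-(allyloxy)prop-1-en-1-yl, F9. Grubbs II then enters at the allyl ether of F9, expels 2,5-dihydrofuran and closes the ring to 30.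

Further compounds

F1 | step 8 | [(2S,3R)-2-{[(4-methoxybenzyl)oxy]methyl}-3-vinyloxiran-2-yl]methanol | OC[C@@]1(COCc2ccc(OC)cc2)O[C@@H]1C=C
F2 | step 8 | [(2R,3R)-2-{[(4-methoxybenzyl)oxy]methyl}-3-vinyloxiran-2-yl]methyl trifluoromethanesulfonate | FC(F)(F)S(=O)(=O)OC[C@@]1(COCc2ccc(OC)cc2)O[C@@H]1C=C
F3 | step 8 | (4R)-4-benzyl-3-{(2S)-2-[(3,4-dimethoxybenzyl)oxy]-3-[(2S,3R)-2-{[(4-methoxybenzyl)oxy]methyl}-3-vinyloxiran-2-yl]propanoyl}-1,3-oxazolidin-2-one | O=C1OC[C@@H](Cc2ccccc2)N1C(=O)[C@@H](OCc1ccc(OC)c(OC)c1)C[C@@]1(COCc2ccc(OC)cc2)O[C@@H]1C=C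
F4 | step 16 | methyl (2Z,4S)-4-[(3,4-dimethoxybenzyl)oxy]-2-{[(3,4-dimethoxybenzyl)oxy]methyl}-5-[(2S,3R)-2-{[(4-methoxybenzyl)oxy]methyl}-3-vinyloxiran-2-yl]-3-[(4-methylphenyl)sulfanyl]pent-2-enoate | COC(=O)/C(COCc1ccc(OC)c(OC)c1)=C(\Sc1ccc(C)cc1)[C@@H](OCc1ccc(OC)c(OC)c1)C[C@@]1(COCc2ccc(OC)cc2)O[C@@H]1C=C
F5 | step 16 | methyl (2Z,4S)-4-[(3,4-dimethoxybenzyl)oxy]-2-{[(3,4-dimethoxybenzyl)oxy]methyl}-5-[(2S,3R)-2-{[(4-methoxybenzyl)oxy]methyl}-3-vinyloxiran-2-yl]-3-[(4-methylphenyl)sulfinyl]pent-2-enoate (sulfur epimers) | COC(=O)/C(COCc1ccc(OC)c(OC)c1)=C(\S(=O)c1ccc(C)cc1)[C@@H](OCc1ccc(OC)c(OC)c1)C[C@@]1(COCc2ccc(OC)cc2)O[C@@H]1C=C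
F6 | step 17 | (2Z,4E)-6-(allyloxy)-3-methylhexa-2,4-dien-1-ol | C=CCOC/C=C/C(C)=C\CO
F7 | step 17 | {(2S,3R)-3-[(1E)-3-(allyloxy)prop-1-en-1-yl]-3-methyloxiran-2-yl}methanol | C=CCOC/C=C/[C@@]1(C)O[C@H]1CO
F8 | step 17 | (2R,3R)-3-[(1E)-3-(allyloxy)prop-1-en-1-yl]-3-methyloxirane-2-carbaldehyde | C=CCOC/C=C/[C@@]1(C)O[C@H]1C=O
F9 | step 17 | (5S)-5-{(2S,3R)-3-[(1E)-3-(allyloxy)prop-1-en-1-yl]-3-methyloxiran-2-yl}-4-{(1S)-1-[(3,4-dimethoxybenzyl)oxy]-2-[(2S,3R)-2-{[(4-methoxybenzyl)oxy]methyl}-3-vinyloxiran-2-yl]ethyl}-3-{[(3,4-dimethoxybenzyl)oxy]methyl}furan-2(5H)-one | C=CCOC/C=C/[C@@]1(C)O[C@H]1[C@H]1OC(=O)C(COCc2ccc(OC)c(OC)c2)=C1[C@@H](OCc1ccc(OC)c(OC)c1)C[C@@]1(COCc2ccc(OC)cc2)O[C@@H]1C=C
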